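Its constants are those of an exercise; the run is a simulation.

How much nucleophile you spend on this flask is your decision, so find the charge that just does the job.

electrophile 0.46 M; gas 20 mM (held); time 2.0 min

    electrophile + nucleophile → acid set free + product (k1 = 0.020 L mol⁻¹ s⁻¹)
    nucleophile + acid set free ⇌ protonated nucleophile, settled at all times (K2 = 450 L mol⁻¹)
    acid set free + free base ⇌ salt of the base, settled at all times (K3 = 32000 L mol⁻¹)
    crystals ⇌ acid set free, rate k4*(cs4 - [acid set free]) while solid is left; crystals form when [acid set free] > cs4 (cs4 = 42 mM, k4 = 0.26 s⁻¹)
    2 electrophile → homo dimer (k5 = 0.020 L mol⁻¹ s⁻¹)
    gas ⇌ free base, rate k6*(csat - [free base]) (k6 = 0.45 s⁻¹, csat = 20 mM)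

- the concentration of nucleophile at which the part of the electrophile that has reacted at 2.0 min is just 90 %, in M

Start by turning constants into times. Treat step 1 as pseudo-first-order, with the free nucleophile steady: to leave 10.0 % of the electrophile charge after 2.0 min, you need a level of 0.959 M, which means a nucleophile time of 0.869 min. But the homo dimer route has its own time at the charged amount, 0.906 min, of the same size, so that guess is too high.

Both routes integrate together. Let r be the nucleophile time over the dimer time. The reciprocal of the fraction left is then one plus r, times the exponential of run time over nucleophile time, less r. Solving with the old r gives 0.717 M. Yet a lower level raises r, so repeat: 0.666 M, then 0.652 M, and as the steps are shrinking I stop there: this is, near enough, the steady free nucleophile that reaches the wanted part in the run time, the needed level.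

That is a free level, though, not a charge. At this level r is 1.41, and step 1 carries 53.0 % of the electrophile charge. Each turn also frees acid. Taking the free base at its saturation, which is a guess, the protonated nucleophile takes 31.4 % of the acid held by it and the salt of the base together. The estimated end loss of free nucleophile, one for each turn of step 1 plus the protonated part, is then 0.320 M. It builds up over an opening time of 0.530 min, shorter than the run time, so I take its mean over the run as 73.5 % of the end loss, and my charge is 0.887 M.

The forecast, at 0.92 M, stands above mine, and holds that “the gas-fed base mops up most of the acid”.

The flask needs 0.906 M. At 1.00 min its free nucleophile was 69.8 % of the charge. The needed level is 71.9 % of that charge. Assume this share for the flask with half this charge of nucleophile: its level is 0.326 M, and the integrated form gives 81.9 % reacted at the end. The run of that flask gives 81.5 % reacted at the end.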